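The 4-methoxycyclohex-2-enone ring (C1 = carbonyl carbon) is read as a Robinson-type annulation product: C3 and C4(OMe) are the carbonyl and α-carbon of methoxyacetaldehyde, and C5–C6–C1–C2 is an α-branched methyl vinyl ketone. One amine-catalysed operation joins them: enamine conjugate addition makes the C4–C5 bond and sets the methoxy stereocenter, and aldol condensation makes the C2=C3 double bond. The precursor is an acyclic 3-methylidenepentan-2-one that already carries the syn aryl-carbinol/methyl side chain from an Evans aldol reaction. Allylation of the cross-conjugated enolate then creates the quaternary C6, and desilylation gives megaphone.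

Key step: step 6

Assumption: the enamine of methoxyacetaldehyde is taken to react as its (E)-isomer on the face remote from the diphenyl(silyloxy)methyl group, as alkyl aldehydes do, so the (S)-catalyst is chosen; if the methoxy group reverses this sense, the (R)-catalyst takes its place.

Step 1
Reactants: 1 3,4,5-trimethoxybenzaldehyde; 2 (R)-4-benzyl-3-propanoyl-1,3-oxazolidin-2-one
Product: 4 (4R)-4-benzyl-3-[(2R,3R)-3-hydroxy-2-methyl-3-(3,4,5-trimethoxyphenyl)propanoyl]-1,3-oxazolidin-2-one, via dibutylboron (Z)-enolate 3 (not isolated)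
Conditions: Bu2BOTf, iPr2NEt, CH2Cl2, 0 °C; then 1, −78 → 0 °C; then pH 7 buffer, MeOH, H2O2, 0 °C
Reagents that add atoms: none
Why: Evans syn-aldol reaction, in which the (Z)-boron enolate reacts through a closed chair transition state with the benzyl group of the auxiliary shielding one enolate face, which should give the 2,3-syn adduct with (2R,3R) configuration, that is, both side-chain stereocenters of the target.

Step 2
Reactants: 4 aldol adduct
Product: 5 (2R,3R)-3-hydroxy-N-methoxy-N,2-dimethyl-3-(3,4,5-trimethoxyphenyl)propanamide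
Conditions: MeNH(OMe)·HCl, AlMe3, CH2Cl2, −20 → 0 °C; then aq. HCl (0.5 M), 0 °C
Reagents that add atoms: N,O-dimethylhydroxylamine hydrochloride, CNOC.Cl
Why: Aluminium-amide transamination of the N-acyl oxazolidinone, assisted by the free β-hydroxyl group, should release the auxiliary and give the N-methoxy-N-methylamide without touching either stereocenter.

Step 3
Reactants: 5 hydroxy amide
Product: 6 (2R,3R)-3-[(tert-butyldimethylsilyl)oxy]-N-methoxy-N,2-dimethyl-3-(3,4,5-trimethoxyphenyl)propanamide
Conditions: TBSOTf, 2,6-lutidine, CH2Cl2, −78 → 0 °C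
Reagents that add atoms: tert-butyldimethylsilyl triflate, CC(C)(C)[Si](C)(C)OS(=O)(=O)C(F)(F)F
Why: Silylation of the secondary benzylic alcohol blocks retro-aldol cleavage and alkoxide chemistry in the basic steps that follow.

Step 4
Reactants: 6 silyl ether amide; 7 ethyl vinyl ether
Product: 9 (4R,5R)-5-[(tert-butyldimethylsilyl)oxy]-2-ethoxy-4-methyl-5-(3,4,5-trimethoxyphenyl)pent-1-en-3-one, via 1-ethoxyvinyllithium 8 (not isolated)
Conditions: 7 (excess), tBuLi, THF, −78 → 0 °C; then 6, −78 → −20 °C; aq. NH4Cl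
Reagents that add atoms: none
Why: Acylation of an α-alkoxyvinyllithium by an N-methoxy-N-methylamide stops at the ketone stage and should install the masked acetyl group at low temperature without enolising the α-stereocenter.

Step 5
Reactants: 9 α-ethoxy enone
Product: 11 (4S,5R)-5-[(tert-butyldimethylsilyl)oxy]-4-methyl-3-methylidene-5-(3,4,5-trimethoxyphenyl)pentan-2-one, via ethoxy diene 10 (not isolated)
Conditions: Ph3PCH3Br, KN(SiMe3)2, THF, −78 → 0 °C; then aq. oxalic acid, THF, 0 °C → rt
Reagents that add atoms: methyltriphenylphosphonium bromide, C[P+](c1ccccc1)(c1ccccc1)c1ccccc1.[Br-]; water, O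
Why: Wittig methylenation of the ketone gives the 2-ethoxy-1,3-diene, whose enol ether is hydrolysed by dilute acid through protonation at its terminal carbon, which unmasks the methyl ketone next to the new methylidene group while the non-stabilised ylide should add faster than it enolises the neighbouring stereocenter.

Step 6
Reactants: 11 methylidene ketone; 12 methoxyacetaldehyde
Product: 16 (4R)-6-[(1R,2S)-1-[(tert-butyldimethylsilyl)oxy]-1-(3,4,5-trimethoxyphenyl)propan-2-yl]-4-methoxycyclohex-2-en-1-one (mixture of C6 epimers), via enamine 13 (not isolated), via keto aldehyde 14 (not isolated), via aldol 15 (not isolated)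
Conditions: (S)-α,α-diphenylprolinol trimethylsilyl ether (20 mol%), 4-nitrophenol (20 mol%), 12 (1.5–3 equiv), toluene, 0 °C → rt; then excess 12 removed in vacuo, iPrOH, LiOH·H2O (0.2 equiv), 0 °C → rt
Reagents that add atoms: none
Why: The secondary amine condenses with aldehyde 12 (far faster than with the hindered ketone 11) to enamine 13, whose methoxy-bearing carbon adds to the unsubstituted methylene terminus of the enone to make the C4–C5 bond and, after hydrolysis, the 1,5-keto aldehyde 14; hydroxide then enolises the methyl ketone, which attacks the aldehyde to give aldol 15 and loses water to make the C2=C3 bond of 16. The closest known reaction type is the amine-catalysed Michael addition of aldehydes to vinyl ketones coupled with aldol condensation (Robinson-type annulation), and α-alkoxy aldehydes are established enamine donors. The single ring is closed by a 6-(enolendo)-exo-trig aldol addition followed by E1cB dehydration. The C4 stereocenter is set by the catalyst, whose diphenyl(silyloxy)methyl group shields one face of the (E)-enamine and should give (4R), while C6 forms as an epimer mixture that is of no consequence because step 7 planarises it. Regioselectivity of ring closure is secured by ring size, since the two other enolisable positions (C6–H and the aldehyde α-carbon) could only close four-membered rings, and the terminal CH2 of the acceptor keeps the conjugate addition feasible despite the α-branch.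

Step 7
Reactants: 16 cyclohexenone; 17 allyl bromide
Product: 19 (4R,6R)-6-[(1R,2S)-1-[(tert-butyldimethylsilyl)oxy]-1-(3,4,5-trimethoxyphenyl)propan-2-yl]-4-methoxy-6-(prop-2-en-1-yl)cyclohex-2-en-1-one, via lithium dienolate 18 (not isolated)
Conditions: LiN(iPr)2, THF, −78 °C; then DMPU, 17, −78 → −20 °C
Reagents that add atoms: none
Why: Kinetic deprotonation at C6 gives the cross-conjugated lithium dienolate, and C-allylation (enolate SN2 alkylation) should place the allyl group on the face opposite both the pseudoaxial C4 methoxy group and the CH(OSi)Ar arm, which allylic 1,3-strain (side-chain C–H eclipsing the enolate C–O bond) holds on that same face, so that the quaternary C6 is set as (6R).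

Step 8
Reactants: 19 O-silyl megaphone
Product: 20 megaphone, (4R,6R)-6-[(1R,2S)-1-hydroxy-1-(3,4,5-trimethoxyphenyl)propan-2-yl]-4-methoxy-6-(prop-2-en-1-yl)cyclohex-2-en-1-one
Conditions: HF·pyridine, pyridine, THF, 0 °C → rt
Reagents that add atoms: none
Why: Fluoride-driven cleavage of the silyl ether under buffered conditions should leave the γ-methoxy enone, the allyl group and the benzylic alcohol untouched and changes no stereocenter.

Compound list
1 | 3,4,5-trimethoxybenzaldehyde | COc1cc(C=O)cc(OC)c1OC | starting material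
2 | (R)-4-benzyl-3-propanoyl-1,3-oxazolidin-2-one | CCC(=O)N1[C@H](Cc2ccccc2)COC1=O | starting material
3 | dibutylboron (Z)-enolate of 2 | C/C=C(\OB(CCCC)CCCC)N1[C@H](Cc2ccccc2)COC1=O | intermediate
4 | (4R)-4-benzyl-3-[(2R,3R)-3-hydroxy-2-methyl-3-(3,4,5-trimethoxyphenyl)propanoyl]-1,3-oxazolidin-2-one | COc1cc(cc(OC)c1OC)[C@H](O)[C@@H](C)C(=O)N1[C@H](Cc2ccccc2)COC1=O | intermediate
5 | (2R,3R)-3-hydroxy-N-methoxy-N,2-dimethyl-3-(3,4,5-trimethoxyphenyl)propanamide | COc1cc(cc(OC)c1OC)[C@H](O)[C@@H](C)C(=O)N(C)OC | intermediate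
6 | (2R,3R)-3-[(tert-butyldimethylsilyl)oxy]-N-methoxy-N,2-dimethyl-3-(3,4,5-trimethoxyphenyl)propanamide | COc1cc(cc(OC)c1OC)[C@H](O[Si](C)(C)C(C)(C)C)[C@@H](C)C(=O)N(C)OC | intermediate
7 | ethyl vinyl ether | C=COCC | starting material
8 | 1-ethoxyvinyllithium | [Li]C(=C)OCC | intermediate
9 | (4R,5R)-5-[(tert-butyldimethylsilyl)oxy]-2-ethoxy-4-methyl-5-(3,4,5-trimethoxyphenyl)pent-1-en-3-one | COc1cc(cc(OC)c1OC)[C@H](O[Si](C)(C)C(C)(C)C)[C@@H](C)C(=O)C(=C)OCC | intermediate
10 | tert-butyl{[(1R,2S)-4-ethoxy-2-methyl-3-methylidene-1-(3,4,5-trimethoxyphenyl)pent-4-en-1-yl]oxy}dimethylsilane | COc1cc(cc(OC)c1OC)[C@H](O[Si](C)(C)C(C)(C)C)[C@@H](C)C(=C)C(=C)OCC | intermediate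
11 | (4S,5R)-5-[(tert-butyldimethylsilyl)oxy]-4-methyl-3-methylidene-5-(3,4,5-trimethoxyphenyl)pentan-2-one | COc1cc(cc(OC)c1OC)[C@H](O[Si](C)(C)C(C)(C)C)[C@@H](C)C(=C)C(C)=O | intermediate
12 | methoxyacetaldehyde | COCC=O | starting material
13 | (S)-2-[diphenyl(trimethylsilyloxy)methyl]-1-[(E)-2-methoxyethenyl]pyrrolidine (enamine of 12 and the catalyst) | CO/C=C/N1CCC[C@H]1C(c1ccccc1)(c1ccccc1)O[Si](C)(C)C | intermediate
14 | (2R,5S,6R)-4-acetyl-6-[(tert-butyldimethylsilyl)oxy]-2-methoxy-5-methyl-6-(3,4,5-trimethoxyphenyl)hexanal (C4 epimers) | COc1cc(cc(OC)c1OC)[C@H](O[Si](C)(C)C(C)(C)C)[C@@H](C)C(C[C@@H](OC)C=O)C(C)=O | intermediate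
15 | (4R)-6-[(1R,2S)-1-[(tert-butyldimethylsilyl)oxy]-1-(3,4,5-trimethoxyphenyl)propan-2-yl]-3-hydroxy-4-methoxycyclohexan-1-one (epimers at C3 and C6) | COc1cc(cc(OC)c1OC)[C@H](O[Si](C)(C)C(C)(C)C)[C@@H](C)C1C[C@@H](OC)C(O)CC1=O | intermediate
16 | (4R)-6-[(1R,2S)-1-[(tert-butyldimethylsilyl)oxy]-1-(3,4,5-trimethoxyphenyl)propan-2-yl]-4-methoxycyclohex-2-en-1-one (C6 epimers) | COc1cc(cc(OC)c1OC)[C@H](O[Si](C)(C)C(C)(C)C)[C@@H](C)C1C[C@@H](OC)C=CC1=O | intermediate
17 | allyl bromide | C=CCBr | starting material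
18 | lithium (4R)-2-[(1R,2S)-1-[(tert-butyldimethylsilyl)oxy]-1-(3,4,5-trimethoxyphenyl)propan-2-yl]-4-methoxycyclohexa-1,5-dien-1-olate | COc1cc(cc(OC)c1OC)[C@H](O[Si](C)(C)C(C)(C)C)[C@@H](C)C1=C([O-])C=C[C@H](OC)C1.[Li+] | intermediate
19 | (4R,6R)-6-[(1R,2S)-1-[(tert-butyldimethylsilyl)oxy]-1-(3,4,5-trimethoxyphenyl)propan-2-yl]-4-methoxy-6-(prop-2-en-1-yl)cyclohex-2-en-1-one | C=CC[C@]1([C@H](C)[C@@H](O[Si](C)(C)C(C)(C)C)c2cc(OC)c(OC)c(OC)c2)C[C@@H](OC)C=CC1=O | intermediate
20 | megaphone, (4R,6R)-6-[(1R,2S)-1-hydroxy-1-(3,4,5-trimethoxyphenyl)propan-2-yl]-4-methoxy-6-(prop-2-en-1-yl)cyclohex-2-en-1-one | C=CC[C@]1([C@H](C)[C@@H](O)c2cc(OC)c(OC)c(OC)c2)C[C@@H](OC)C=CC1=O | target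

Total step count: 8. Longest linear sequence: 8 steps (1 and 2 to 20).

Steps most likely to fail

Step 6. Conjugate addition to the α-branched enone may be slow and the methoxy aldehyde may self-condense. The C4 configuration may also erode during the hydroxide-mediated cyclodehydration, by enolisation of the α-methoxy aldehyde before ring closure or by γ-deprotonation of the product. The fallback keeps the conjugate addition but closes the ring by olefination instead of aldol dehydration, so no hydroxide is needed. It sets out from 11: the kinetic lithium enolate (LiN(iPr)2, THF, −78 °C) is C-phosphinylated with ClP(OEt)2 to diethyl [(4S,5R)-5-[(tert-butyldimethylsilyl)oxy]-4-methyl-3-methylidene-2-oxo-5-(3,4,5-trimethoxyphenyl)pentyl]phosphonite F1. Oxidation in the same flask (H2O2, trivalent to pentavalent phosphorus) gives the corresponding diethyl β-ketophosphonate F2. Amine-catalysed conjugate addition of 12 under the conditions of step 6 (first stage only) gives diethyl [(5R)-3-[(1R,2S)-1-[(tert-butyldimethylsilyl)oxy]-1-(3,4,5-trimethoxyphenyl)propan-2-yl]-5-methoxy-2,6-dioxohexyl]phosphonate F3. Intramolecular Horner–Wadsworth–Emmons olefination (LiCl, iPr2NEt, MeCN, rt) then closes the ring and the route is rejoined at 16.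

Step 7. Facial selectivity at the crowded enolate carbon may be poor, α′-deprotonation of the tertiary C6–H may be incomplete, and O-allylation may compete. The fallback replaces substrate-controlled alkylation by catalyst-controlled palladium-catalysed decarboxylative allylation (Tsuji allylation). It sets out from 16: LiN(SiMe3)2 and TMEDA in THF at −78 °C, then allyl chloroformate, give prop-2-en-1-yl (4R)-2-[(1R,2S)-1-[(tert-butyldimethylsilyl)oxy]-1-(3,4,5-trimethoxyphenyl)propan-2-yl]-4-methoxycyclohexa-1,5-dien-1-yl carbonate F4. Pd2(dba)3 with (S)-t-Bu-PHOX in THF at rt should then deliver the allyl group to C6 in the sense that the ligand shows for 2-alkyl-2-allylcyclohexanones, which corresponds to (6R). The route is rejoined at 19.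

Step 5. The basic ylide may enolise the ketone, which would epimerise the methyl-bearing carbon or eliminate silanolate, and methylenation of the hindered carbonyl may stall. The fallback builds the same diene by cross-coupling instead of carbonyl olefination. It sets out from 6: MeMgBr (THF, 0 °C) gives (3R,4R)-4-[(tert-butyldimethylsilyl)oxy]-3-methyl-4-(3,4,5-trimethoxyphenyl)butan-2-one F5. Kinetic enolisation at the methyl group (KN(SiMe3)2, THF, −78 °C) and trapping with PhNTf2 give (3R,4R)-4-[(tert-butyldimethylsilyl)oxy]-3-methyl-4-(3,4,5-trimethoxyphenyl)but-1-en-2-yl trifluoromethanesulfonate F6. Stille coupling with tributyl(1-ethoxyvinyl)stannane (Pd(PPh3)4, LiCl, THF, reflux) gives the ethoxy diene, rejoining the route at 10, which is hydrolysed to 11 as in step 5.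

Further compounds
F1 | step 6 | diethyl [(4S,5R)-5-[(tert-butyldimethylsilyl)oxy]-4-methyl-3-methylidene-2-oxo-5-(3,4,5-trimethoxyphenyl)pentyl]phosphonite | COc1cc(cc(OC)c1OC)[C@H](O[Si](C)(C)C(C)(C)C)[C@@H](C)C(=C)C(=O)CP(OCC)OCC
F2 | step 6 | diethyl [(4S,5R)-5-[(tert-butyldimethylsilyl)oxy]-4-methyl-3-methylidene-2-oxo-5-(3,4,5-trimethoxyphenyl)pentyl]phosphonate | COc1cc(cc(OC)c1OC)[C@H](O[Si](C)(C)C(C)(C)C)[C@@H](C)C(=C)C(=O)CP(=O)(OCC)OCC
F3 | step 6 | diethyl [(5R)-3-[(1R,2S)-1-[(tert-butyldimethylsilyl)oxy]-1-(3,4,5-trimethoxyphenyl)propan-2-yl]-5-methoxy-2,6-dioxohexyl]phosphonate (C3 epimers) | COc1cc(cc(OC)c1OC)[C@H](O[Si](C)(C)C(C)(C)C)[C@@H](C)C(C[C@@H](OC)C=O)C(=O)CP(=O)(OCC)OCC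
F4 | step 7 | prop-2-en-1-yl (4R)-2-[(1R,2S)-1-[(tert-butyldimethylsilyl)oxy]-1-(3,4,5-trimethoxyphenyl)propan-2-yl]-4-methoxycyclohexa-1,5-dien-1-yl carbonate | COc1cc(cc(OC)c1OC)[C@H](O[Si](C)(C)C(C)(C)C)[C@@H](C)C1=C(OC(=O)OCC=C)C=C[C@H](OC)C1
F5 | step 5 | (3R,4R)-4-[(tert-butyldimethylsilyl)oxy]-3-methyl-4-(3,4,5-trimethoxyphenyl)butan-2-one | COc1cc(cc(OC)c1OC)[C@H](O[Si](C)(C)C(C)(C)C)[C@@H](C)C(C)=O
F6 | step 5 | (3R,4R)-4-[(tert-butyldimethylsilyl)oxy]-3-methyl-4-(3,4,5-trimethoxyphenyl)but-1-en-2-yl trifluoromethanesulfonate | COc1cc(cc(OC)c1OC)[C@H](O[Si](C)(C)C(C)(C)C)[C@@H](C)C(=C)OS(=O)(=O)C(F)(F)F
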